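**Retrosynthetic overview**

1. The seven-membered tropolone ring is made last, by oxidative catechol-plus-pyrogallol condensation of ring B of epicatechin gallate 18 with the 2,3,4-trihydroxyphenyl ring of flavan 28 (one pyrogallol carbon leaves as CO2). The 4-substituted pyrogallol places the second flavan on C7 of the benzotropolone, next to the tropolone C6–OH.
2. Each flavan comes from a racemic flavan-3-one by hydrogenation with dynamic kinetic resolution, which sets the (2R,3R)-cis pair; the ketone comes from a 3-siloxy-4H-chromene.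
3. Ring C of the galloylated flavan is closed by forming C3–C4 and O1–C8a together: an alpha-siloxy aryl ketone (O1–C2–C3) is C-benzylated by 2-bromo-4,6-dibenzyloxybenzyl chloride (C4, C8a) and the enolate is then O-arylated under copper catalysis in the same pot. The same annulation builds the second flavan.
4. Enabling feature: in ring C, O1 and C3 are 1,3-related through C2, and C2 carries only the ring B aryl group besides. At the C2-ketone level O1–C2=C3 is therefore the only possible enolate, and ring A supplies the matching 1,3-pair, benzylic C4 and the ortho aryl carbon C8a.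
5. Ring order: ring C of 13 and of 25 (rings A and B enter as arenes), then the gallate, then the seven-membered ring.

Key step: step 8

Assumption: the structure is taken exactly as drawn, i.e. the benzotropolone isomer with the non-galloylated flavan on C7 and both flavan units (2R,3R)-2,3-cis; compounds 1, 7, 16 and 19 are taken as catalogue materials.

**Route**

Step 1
Reactants: 1 5-bromobenzene-1,3-diol
Product: 2 1,3-bis(benzyloxy)-5-bromobenzene
Conditions: BnBr (2.2 equiv), K2CO3, DMF, 60 °C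
Reagents that add atoms: benzyl bromide, BrCc1ccccc1
Why: Williamson ether synthesis of both phenols; the aryl bromide is untouched and is kept as the later leaving group on C8a.

Step 2
Reactants: 2 1,3-bis(benzyloxy)-5-bromobenzene
Product: 4 2,4-bis(benzyloxy)-6-bromobenzaldehyde, via iminium salt 3 (not isolated)
Conditions: POCl3, DMF, 0 → 80 °C; then H2O, rt
Reagents that add atoms: N,N-dimethylformamide, CN(C)C=O; water, O
Why: Vilsmeier–Haack formylation of the activated arene, expected next to bromine (para to one ether, ortho to the other) and not at the more hindered carbon between the two ethers, which puts the future C4 on the future C4a.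

Step 3
Reactants: 4 2,4-bis(benzyloxy)-6-bromobenzaldehyde
Product: 5 [2,4-bis(benzyloxy)-6-bromophenyl]methanol
Conditions: NaBH4, THF/MeOH, 0 °C
Reagents that add atoms: none
Why: Borohydride reduction of an aryl aldehyde; aryl bromide and benzyl ethers are inert.

Step 4
Reactants: 5 [2,4-bis(benzyloxy)-6-bromophenyl]methanol
Product: 6 1,5-bis(benzyloxy)-3-bromo-2-(chloromethyl)benzene
Conditions: SOCl2, pyridine, CH2Cl2, −10 → 0 °C; used crude at once
Reagents that add atoms: thionyl chloride, O=S(Cl)Cl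
Why: Chlorodehydroxylation of an electron-rich benzylic alcohol through its chlorosulfite; the chloride is the more manageable halide of this easily ionised benzyl system.

Step 5
Reactants: 7 1-(3,4-dihydroxyphenyl)ethan-1-one
Product: 8 1-[3,4-bis(benzyloxy)phenyl]ethan-1-one
Conditions: BnBr (2.2 equiv), K2CO3, DMF, 60 °C
Reagents that add atoms: benzyl bromide, BrCc1ccccc1
Why: Williamson ether synthesis that protects the ring B catechol as benzyl ethers.

Step 6
Reactants: 8 1-[3,4-bis(benzyloxy)phenyl]ethan-1-one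
Product: 9 ({1-[3,4-bis(benzyloxy)phenyl]ethenyl}oxy)tri(propan-2-yl)silane
Conditions: i-Pr3SiOTf, Et3N, CH2Cl2, 0 °C → rt
Reagents that add atoms: triisopropylsilyl trifluoromethanesulfonate, CC(C)[Si](OS(=O)(=O)C(F)(F)F)(C(C)C)C(C)C
Why: Soft enolisation and O-silylation of an aryl methyl ketone to its silyl enol ether.

Step 7
Reactants: 9 ({1-[3,4-bis(benzyloxy)phenyl]ethenyl}oxy)tri(propan-2-yl)silane
Product: 11 1-[3,4-bis(benzyloxy)phenyl]-2-[(triisopropylsilyl)oxy]ethan-1-one, via siloxy epoxide 10 (not isolated)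
Conditions: mCPBA (1.05 equiv), CH2Cl2, −20 → 0 °C
Reagents that add atoms: 3-chloroperoxybenzoic acid, OOC(=O)c1cccc(Cl)c1
Why: Rubottom oxidation: epoxidation of the enol ether and a 1,4 silyl shift as the epoxide opens should deliver the alpha-siloxy ketone with O3 in place and already protected.

Step 8
Reactants: 11 1-[3,4-bis(benzyloxy)phenyl]-2-[(triisopropylsilyl)oxy]ethan-1-one; 6 1,5-bis(benzyloxy)-3-bromo-2-(chloromethyl)benzene
Product: 13 5,7-bis(benzyloxy)-2-[3,4-bis(benzyloxy)phenyl]-3-[(triisopropylsilyl)oxy]-4H-chromene, via bromo ketone 12 (not isolated)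
Conditions: NaN(SiMe3)2 (1.05 equiv), THF, −78 °C; 6, −78 → 0 °C; then CuI (10 mol%), 1,10-phenanthroline (20 mol%), Cs2CO3 (2 equiv), DMF, 90 °C
Reagents that add atoms: none
Why: Proposed new method: the sodium enolate of 11 is benzylated at C3 by the doubly alkoxy-activated chloride 6 to give 12 (bond C3–C4), and the tetrasubstituted enolate of 12, formed reversibly by Cs2CO3, then undergoes intramolecular Ullmann-type O-arylation at the ortho bromide (oxidative addition at monovalent copper, C–O reductive elimination) to make O1–C8a. The closest known reaction type is the CuI-catalysed domino C-benzylation/O-arylation of 1,3-dicarbonyl compounds with 2-bromobenzyl bromides to 4H-chromenes, together with copper-catalysed enolate O-arylation to benzofurans; the extension lies in the non-stabilised alpha-siloxy aryl ketone. Ring C closes as a six-membered ring by attack of the enolate oxygen O1 on the aryl carbon C8a, formally 6-exo with respect to the C–Br bond that breaks. The C3 stereocentre of 12 is erased on enolisation, so no stereocentre leaves this step and both are set in step 10. The step needs C- before O-alkylation (soft benzylic electrophile, sodium enolate in THF), a single site of enolisation (C2 carries the ring B aryl group, so only C3–H is acidic and only O1 can become an enolate oxygen) and no route to a five-membered ring (O3 is capped by the bulky triisopropylsilyl group, chosen to suppress a 1,4 oxygen-to-oxygen silyl shift).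

Step 9
Reactants: 13 5,7-bis(benzyloxy)-2-[3,4-bis(benzyloxy)phenyl]-3-[(triisopropylsilyl)oxy]-4H-chromene
Product: 14 5,7-bis(benzyloxy)-2-[3,4-bis(benzyloxy)phenyl]chroman-3-one (racemic)
Conditions: Bu4NF, AcOH, THF, 0 °C
Reagents that add atoms: none
Why: Fluoride cleaves the silyl enol ether and the C3 enolate is protonated at C2 under acetic acid buffering, which should give the ketone without the strong acid that could open ring C.

Step 10
Reactants: 14 5,7-bis(benzyloxy)-2-[3,4-bis(benzyloxy)phenyl]chroman-3-one (racemic)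
Product: 15 (2R,3R)-5,7-bis(benzyloxy)-2-[3,4-bis(benzyloxy)phenyl]chroman-3-ol
Conditions: H2 (10 atm), RuCl2[(S)-xylbinap][(S)-daipen] (1 mol%), KOt-Bu (10 mol%), i-PrOH/THF, 25 °C
Reagents that add atoms: none
Why: Noyori-type hydrogenation of a racemic alpha-aryl cyclic ketone with dynamic kinetic resolution: C2 racemises through the enolate under catalytic base while the chiral divalent ruthenium hydride should reduce the (2R) ketone faster and deliver hydride trans to the C2 aryl group, so the catalyst selects C2 and the C2 substituent sets C3 as 2,3-cis; the (S),(S) catalyst is the proposed sense, to be confirmed by correlation, with the mirror-image catalyst as the direct remedy.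

Step 11
Reactants: 15 (2R,3R)-5,7-bis(benzyloxy)-2-[3,4-bis(benzyloxy)phenyl]chroman-3-ol; 16 3,4,5-tris(benzyloxy)benzoyl chloride
Product: 17 (2R,3R)-5,7-bis(benzyloxy)-2-[3,4-bis(benzyloxy)phenyl]chroman-3-yl 3,4,5-tris(benzyloxy)benzoate
Conditions: Et3N, DMAP (cat.), CH2Cl2, 0 °C → rt
Reagents that add atoms: none
Why: DMAP-catalysed acylation of the hindered secondary alcohol by the acid chloride; no stereocentre is touched.

Step 12
Reactants: 17 (2R,3R)-5,7-bis(benzyloxy)-2-[3,4-bis(benzyloxy)phenyl]chroman-3-yl 3,4,5-tris(benzyloxy)benzoate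
Product: 18 (2R,3R)-2-(3,4-dihydroxyphenyl)-5,7-dihydroxychroman-3-yl 3,4,5-trihydroxybenzoate
Conditions: H2 (1 atm), Pd(OH)2/C, THF/MeOH, rt
Reagents that add atoms: none
Why: Hydrogenolysis of the seven benzyl ethers under neutral conditions that should leave the gallate ester and the benzylic C2–O1 bond intact.

Step 13
Reactants: 19 1-(2,3,4-trihydroxyphenyl)ethan-1-one
Product: 20 1-[2,3,4-tris(benzyloxy)phenyl]ethan-1-one
Conditions: BnBr (3.5 equiv), K2CO3, DMF, 70 °C
Reagents that add atoms: benzyl bromide, BrCc1ccccc1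
Why: Williamson ether synthesis; excess halide and heat are used to alkylate the hydrogen-bonded ortho phenol as well.

Step 14
Reactants: 20 1-[2,3,4-tris(benzyloxy)phenyl]ethan-1-one
Product: 21 ({1-[2,3,4-tris(benzyloxy)phenyl]ethenyl}oxy)tri(propan-2-yl)silane
Conditions: i-Pr3SiOTf, Et3N, CH2Cl2, 0 °C → rt
Reagents that add atoms: triisopropylsilyl trifluoromethanesulfonate, CC(C)[Si](OS(=O)(=O)C(F)(F)F)(C(C)C)C(C)C
Why: Soft enolisation and O-silylation as in step 6.

Step 15
Reactants: 21 ({1-[2,3,4-tris(benzyloxy)phenyl]ethenyl}oxy)tri(propan-2-yl)silane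
Product: 23 1-[2,3,4-tris(benzyloxy)phenyl]-2-[(triisopropylsilyl)oxy]ethan-1-one, via siloxy epoxide 22 (not isolated)
Conditions: mCPBA (1.05 equiv), CH2Cl2, −20 → 0 °C
Reagents that add atoms: 3-chloroperoxybenzoic acid, OOC(=O)c1cccc(Cl)c1
Why: Rubottom oxidation as in step 7.

Step 16
Reactants: 23 1-[2,3,4-tris(benzyloxy)phenyl]-2-[(triisopropylsilyl)oxy]ethan-1-one; 6 1,5-bis(benzyloxy)-3-bromo-2-(chloromethyl)benzene
Product: 25 5,7-bis(benzyloxy)-2-[2,3,4-tris(benzyloxy)phenyl]-3-[(triisopropylsilyl)oxy]-4H-chromene, via bromo ketone 24 (not isolated)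
Conditions: NaN(SiMe3)2 (1.05 equiv), THF, −78 °C; 6, −78 → 0 °C; then CuI (10 mol%), 1,10-phenanthroline (20 mol%), Cs2CO3 (2 equiv), DMF, 90 °C
Reagents that add atoms: none
Why: Proposed new method: as in step 8, the only possible enolate of 23 is benzylated at C3 by 6 and the tetrasubstituted enolate of 24 is then O-arylated at the ortho bromide (oxidative addition at monovalent copper, C–O reductive elimination) to close ring C; the closest known reaction type is the CuI-catalysed domino C-benzylation/O-arylation of 1,3-dicarbonyl compounds with 2-bromobenzyl bromides to 4H-chromenes, extended here to a non-stabilised alpha-siloxy aryl ketone that also carries an ortho benzyloxy group.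

Step 17
Reactants: 25 5,7-bis(benzyloxy)-2-[2,3,4-tris(benzyloxy)phenyl]-3-[(triisopropylsilyl)oxy]-4H-chromene
Product: 26 5,7-bis(benzyloxy)-2-[2,3,4-tris(benzyloxy)phenyl]chroman-3-one (racemic)
Conditions: Bu4NF, AcOH, THF, 0 °C
Reagents that add atoms: none
Why: Buffered fluoride cleavage of the silyl enol ether with C2 protonation, as in step 9.

Step 18
Reactants: 26 5,7-bis(benzyloxy)-2-[2,3,4-tris(benzyloxy)phenyl]chroman-3-one (racemic)
Product: 27 (2R,3R)-5,7-bis(benzyloxy)-2-[2,3,4-tris(benzyloxy)phenyl]chroman-3-ol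
Conditions: H2 (10 atm), RuCl2[(S)-xylbinap][(S)-daipen] (1 mol%), KOt-Bu (10 mol%), i-PrOH/THF, 25 °C
Reagents that add atoms: none
Why: Noyori-type hydrogenation with dynamic kinetic resolution as in step 10, the catalyst selecting the (2R) enantiomer of the racemising ketone and the C2 aryl group directing hydride to give the cis alcohol.

Step 19
Reactants: 27 (2R,3R)-5,7-bis(benzyloxy)-2-[2,3,4-tris(benzyloxy)phenyl]chroman-3-ol
Product: 28 (2R,3R)-2-(2,3,4-trihydroxyphenyl)chromane-3,5,7-triol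
Conditions: H2 (1 atm), Pd(OH)2/C, THF/MeOH, rt; handled under argon and used at once
Reagents that add atoms: none
Why: Neutral hydrogenolysis of the five benzyl ethers; neutral conditions and immediate use are meant to avoid C2 epimerisation of this ortho/para-hydroxylated flavan.

Step 20
Reactants: 18 (2R,3R)-2-(3,4-dihydroxyphenyl)-5,7-dihydroxychroman-3-yl 3,4,5-trihydroxybenzoate; 28 (2R,3R)-2-(2,3,4-trihydroxyphenyl)chromane-3,5,7-triol
Product: 30 CNP0217128.1, via ortho-quinone 29 (not isolated)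
Conditions: horseradish peroxidase, H2O2 (3 equiv, slow addition), acetone/citrate–phosphate buffer pH 5, rt
Reagents that add atoms: none
Why: Biomimetic benzotropolone synthesis of the theaflavin type: ring B of 18 is oxidised to ortho-quinone 29, the pyrogallol ring of 28 adds through its free carbon ortho to the 4-OH and para to the 2-OH, and further oxidation, carbonyl addition, ring expansion and loss of the adjacent C–OH carbon as CO2 should give the tropolone with the flavan of 28 on C7, without touching the four stereocentres.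

**Compound list**

1 | 5-bromobenzene-1,3-diol | Oc1cc(O)cc(Br)c1 | starting material
2 | 1,3-bis(benzyloxy)-5-bromobenzene | Brc1cc(OCc2ccccc2)cc(OCc2ccccc2)c1 | intermediate
3 | N-[2,4-bis(benzyloxy)-6-bromobenzylidene]-N-methylmethanaminium dichlorophosphate | C[N+](C)=Cc1c(Br)cc(OCc2ccccc2)cc1OCc1ccccc1.[O-]P(=O)(Cl)Cl | intermediate (not isolated)
4 | 2,4-bis(benzyloxy)-6-bromobenzaldehyde | O=Cc1c(Br)cc(OCc2ccccc2)cc1OCc1ccccc1 | intermediate
5 | [2,4-bis(benzyloxy)-6-bromophenyl]methanol | OCc1c(Br)cc(OCc2ccccc2)cc1OCc1ccccc1 | intermediate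
6 | 1,5-bis(benzyloxy)-3-bromo-2-(chloromethyl)benzene | ClCc1c(Br)cc(OCc2ccccc2)cc1OCc1ccccc1 | intermediate
7 | 1-(3,4-dihydroxyphenyl)ethan-1-one | CC(=O)c1ccc(O)c(O)c1 | starting material
8 | 1-[3,4-bis(benzyloxy)phenyl]ethan-1-one | CC(=O)c1ccc(OCc2ccccc2)c(OCc2ccccc2)c1 | intermediate
9 | ({1-[3,4-bis(benzyloxy)phenyl]ethenyl}oxy)tri(propan-2-yl)silane | C=C(O[Si](C(C)C)(C(C)C)C(C)C)c1ccc(OCc2ccccc2)c(OCc2ccccc2)c1 | intermediate
10 | ({2-[3,4-bis(benzyloxy)phenyl]oxiran-2-yl}oxy)tri(propan-2-yl)silane (racemic) | CC(C)[Si](OC1(CO1)c1ccc(OCc2ccccc2)c(OCc2ccccc2)c1)(C(C)C)C(C)C | intermediate (not isolated)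
11 | 1-[3,4-bis(benzyloxy)phenyl]-2-[(triisopropylsilyl)oxy]ethan-1-one | CC(C)[Si](OCC(=O)c1ccc(OCc2ccccc2)c(OCc2ccccc2)c1)(C(C)C)C(C)C | intermediate
12 | 1-[3,4-bis(benzyloxy)phenyl]-3-[2,4-bis(benzyloxy)-6-bromophenyl]-2-[(triisopropylsilyl)oxy]propan-1-one (racemic) | CC(C)[Si](OC(Cc1c(Br)cc(OCc2ccccc2)cc1OCc1ccccc1)C(=O)c1ccc(OCc2ccccc2)c(OCc2ccccc2)c1)(C(C)C)C(C)C | intermediate (not isolated)
13 | 5,7-bis(benzyloxy)-2-[3,4-bis(benzyloxy)phenyl]-3-[(triisopropylsilyl)oxy]-4H-chromene | CC(C)[Si](OC1=C(Oc2cc(OCc3ccccc3)cc(OCc3ccccc3)c2C1)c1ccc(OCc2ccccc2)c(OCc2ccccc2)c1)(C(C)C)C(C)C | intermediate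
14 | 5,7-bis(benzyloxy)-2-[3,4-bis(benzyloxy)phenyl]chroman-3-one (racemic) | O=C1Cc2c(OCc3ccccc3)cc(OCc3ccccc3)cc2OC1c1ccc(OCc2ccccc2)c(OCc2ccccc2)c1 | intermediate
15 | (2R,3R)-5,7-bis(benzyloxy)-2-[3,4-bis(benzyloxy)phenyl]chroman-3-ol | O[C@@H]1Cc2c(OCc3ccccc3)cc(OCc3ccccc3)cc2O[C@@H]1c1ccc(OCc2ccccc2)c(OCc2ccccc2)c1 | intermediate
16 | 3,4,5-tris(benzyloxy)benzoyl chloride | O=C(Cl)c1cc(OCc2ccccc2)c(OCc2ccccc2)c(OCc2ccccc2)c1 | starting material
17 | (2R,3R)-5,7-bis(benzyloxy)-2-[3,4-bis(benzyloxy)phenyl]chroman-3-yl 3,4,5-tris(benzyloxy)benzoate | O=C(O[C@@H]1Cc2c(OCc3ccccc3)cc(OCc3ccccc3)cc2O[C@@H]1c1ccc(OCc2ccccc2)c(OCc2ccccc2)c1)c1cc(OCc2ccccc2)c(OCc2ccccc2)c(OCc2ccccc2)c1 | intermediate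
18 | (2R,3R)-2-(3,4-dihydroxyphenyl)-5,7-dihydroxychroman-3-yl 3,4,5-trihydroxybenzoate (epicatechin 3-O-gallate) | O=C(O[C@@H]1Cc2c(O)cc(O)cc2O[C@@H]1c1ccc(O)c(O)c1)c1cc(O)c(O)c(O)c1 | intermediate
19 | 1-(2,3,4-trihydroxyphenyl)ethan-1-one | CC(=O)c1ccc(O)c(O)c1O | starting material
20 | 1-[2,3,4-tris(benzyloxy)phenyl]ethan-1-one | CC(=O)c1ccc(OCc2ccccc2)c(OCc2ccccc2)c1OCc1ccccc1 | intermediate
21 | ({1-[2,3,4-tris(benzyloxy)phenyl]ethenyl}oxy)tri(propan-2-yl)silane | C=C(O[Si](C(C)C)(C(C)C)C(C)C)c1ccc(OCc2ccccc2)c(OCc2ccccc2)c1OCc1ccccc1 | intermediate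
22 | ({2-[2,3,4-tris(benzyloxy)phenyl]oxiran-2-yl}oxy)tri(propan-2-yl)silane (racemic) | CC(C)[Si](OC1(CO1)c1ccc(OCc2ccccc2)c(OCc2ccccc2)c1OCc1ccccc1)(C(C)C)C(C)C | intermediate (not isolated)
23 | 1-[2,3,4-tris(benzyloxy)phenyl]-2-[(triisopropylsilyl)oxy]ethan-1-one | CC(C)[Si](OCC(=O)c1ccc(OCc2ccccc2)c(OCc2ccccc2)c1OCc1ccccc1)(C(C)C)C(C)C | intermediate
24 | 3-[2,4-bis(benzyloxy)-6-bromophenyl]-1-[2,3,4-tris(benzyloxy)phenyl]-2-[(triisopropylsilyl)oxy]propan-1-one (racemic) | CC(C)[Si](OC(Cc1c(Br)cc(OCc2ccccc2)cc1OCc1ccccc1)C(=O)c1ccc(OCc2ccccc2)c(OCc2ccccc2)c1OCc1ccccc1)(C(C)C)C(C)C | intermediate (not isolated)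
25 | 5,7-bis(benzyloxy)-2-[2,3,4-tris(benzyloxy)phenyl]-3-[(triisopropylsilyl)oxy]-4H-chromene | CC(C)[Si](OC1=C(Oc2cc(OCc3ccccc3)cc(OCc3ccccc3)c2C1)c1ccc(OCc2ccccc2)c(OCc2ccccc2)c1OCc1ccccc1)(C(C)C)C(C)C | intermediate
26 | 5,7-bis(benzyloxy)-2-[2,3,4-tris(benzyloxy)phenyl]chroman-3-one (racemic) | O=C1Cc2c(OCc3ccccc3)cc(OCc3ccccc3)cc2OC1c1ccc(OCc2ccccc2)c(OCc2ccccc2)c1OCc1ccccc1 | intermediate
27 | (2R,3R)-5,7-bis(benzyloxy)-2-[2,3,4-tris(benzyloxy)phenyl]chroman-3-ol | O[C@@H]1Cc2c(OCc3ccccc3)cc(OCc3ccccc3)cc2O[C@@H]1c1ccc(OCc2ccccc2)c(OCc2ccccc2)c1OCc1ccccc1 | intermediate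
28 | (2R,3R)-2-(2,3,4-trihydroxyphenyl)chromane-3,5,7-triol | O[C@@H]1Cc2c(O)cc(O)cc2O[C@@H]1c1ccc(O)c(O)c1O | intermediate
29 | (2R,3R)-2-(3,4-dioxocyclohexa-1,5-dien-1-yl)-5,7-dihydroxychroman-3-yl 3,4,5-trihydroxybenzoate | O=C(O[C@@H]1Cc2c(O)cc(O)cc2O[C@@H]1C3=CC(=O)C(=O)C=C3)c1cc(O)c(O)c(O)c1 | intermediate (not isolated)
30 | CNP0217128.1, (2R,3R)-5,7-dihydroxy-2-{3,4,6-trihydroxy-5-oxo-7-[(2R,3R)-3,5,7-trihydroxychroman-2-yl]-5H-benzo[7]annulen-1-yl}chroman-3-yl 3,4,5-trihydroxybenzoate | O=C(O[C@@H]1Cc2c(O)cc(O)cc2O[C@@H]1c1cc(O)c(O)c2c(=O)c(O)c([C@H]3Oc4cc(O)cc(O)c4C[C@H]3O)ccc12)c1cc(O)c(O)c(O)c1 | target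

**Step count and risks**

Total: 20 steps. Longest linear sequence: 10 steps (steps 1–4, 8–12, 20).

Steps most likely to fail:

1. Step 8. The enolate of 12 may undergo a 1,4 oxygen-to-oxygen silyl shift followed by five-membered O-arylation, or the copper-mediated C–O coupling may stall at the hindered tetrasubstituted enolate and give protodebromination. The fallback sets out from 11 and 6 and returns at 14, forming the two bonds in separate, known operations. The alkylation stage alone (NaN(SiMe3)2, THF, −78 → 0 °C) is worked up and 12 is isolated. NaBH4 in THF/MeOH reduces the ketone to the bromo alcohol F1, whose diastereomer ratio is of no consequence. Intramolecular Buchwald-type etherification of the secondary benzylic alcohol with the aryl bromide (Pd(OAc)2, 2-(di-tert-butylphosphino)-1,1'-binaphthyl, Cs2CO3, toluene, 80 °C) closes ring C to the 3-siloxyflavan F2; only O1 can close because O3 is silylated. Bu4NF in THF gives the flavan-3-ol F3, and Dess–Martin periodinane in CH2Cl2 oxidises it to 14, where the dynamic kinetic hydrogenation resets both stereocentres.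

2. Step 16. The same silyl migration or stalled coupling is possible, made more likely by the ortho benzyloxy group beside the ketone. The fallback sets out from 23 and 6 and returns at 26. Compound 24 is isolated after the alkylation stage and reduced with NaBH4 to the bromo alcohol F4. The same palladium-catalysed etherification gives the 3-siloxyflavan F5, Bu4NF gives the flavan-3-ol F6, and Dess–Martin oxidation gives 26.

3. Step 20. Chemoselectivity of the oxidation may be lost: the galloyl pyrogallol of 18 can enter the condensation in place of the trihydroxyphenyl ring of 28, and 28 can self-condense, leaving a mixture from which the product is hard to separate. The fallback sets out from 15 and returns at 30, with the galloyl group masked during the oxidation. Compound 15 is acylated with 3,4,5-triacetoxybenzoyl chloride (Et3N, DMAP, CH2Cl2) to the tetrabenzyl triacetylgallate F7. Hydrogenolysis (H2, Pd(OH)2/C, THF/MeOH) gives epicatechin 3-O-(3,4,5-triacetoxybenzoate) F8, in which only ring B can form a quinone. Condensation with 28 under the conditions of step 20 gives the benzotropolone triacetate F9, and mild deacetylation of the aryl acetates (NH4OAc, MeOH/H2O, rt, under argon) gives 30.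

**Further compounds**

F1 | step 8 | 1-[3,4-bis(benzyloxy)phenyl]-3-[2,4-bis(benzyloxy)-6-bromophenyl]-2-[(triisopropylsilyl)oxy]propan-1-ol (racemic, diastereomer mixture) | CC(C)[Si](OC(Cc1c(Br)cc(OCc2ccccc2)cc1OCc1ccccc1)C(O)c1ccc(OCc2ccccc2)c(OCc2ccccc2)c1)(C(C)C)C(C)C
F2 | step 8 | 5,7-bis(benzyloxy)-2-[3,4-bis(benzyloxy)phenyl]-3-[(triisopropylsilyl)oxy]chromane (racemic, cis/trans mixture) | CC(C)[Si](OC1Cc2c(OCc3ccccc3)cc(OCc3ccccc3)cc2OC1c1ccc(OCc2ccccc2)c(OCc2ccccc2)c1)(C(C)C)C(C)C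
F3 | step 8 | 5,7-bis(benzyloxy)-2-[3,4-bis(benzyloxy)phenyl]chroman-3-ol (racemic, cis/trans mixture) | OC1Cc2c(OCc3ccccc3)cc(OCc3ccccc3)cc2OC1c1ccc(OCc2ccccc2)c(OCc2ccccc2)c1
F4 | step 16 | 3-[2,4-bis(benzyloxy)-6-bromophenyl]-1-[2,3,4-tris(benzyloxy)phenyl]-2-[(triisopropylsilyl)oxy]propan-1-ol (racemic, diastereomer mixture) | CC(C)[Si](OC(Cc1c(Br)cc(OCc2ccccc2)cc1OCc1ccccc1)C(O)c1ccc(OCc2ccccc2)c(OCc2ccccc2)c1OCc1ccccc1)(C(C)C)C(C)C
F5 | step 16 | 5,7-bis(benzyloxy)-2-[2,3,4-tris(benzyloxy)phenyl]-3-[(triisopropylsilyl)oxy]chromane (racemic, cis/trans mixture) | CC(C)[Si](OC1Cc2c(OCc3ccccc3)cc(OCc3ccccc3)cc2OC1c1ccc(OCc2ccccc2)c(OCc2ccccc2)c1OCc1ccccc1)(C(C)C)C(C)C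
F6 | step 16 | 5,7-bis(benzyloxy)-2-[2,3,4-tris(benzyloxy)phenyl]chroman-3-ol (racemic, cis/trans mixture) | OC1Cc2c(OCc3ccccc3)cc(OCc3ccccc3)cc2OC1c1ccc(OCc2ccccc2)c(OCc2ccccc2)c1OCc1ccccc1
F7 | step 20 | (2R,3R)-5,7-bis(benzyloxy)-2-[3,4-bis(benzyloxy)phenyl]chroman-3-yl 3,4,5-triacetoxybenzoate | CC(=O)Oc1cc(cc(OC(C)=O)c1OC(C)=O)C(=O)O[C@@H]1Cc2c(OCc3ccccc3)cc(OCc3ccccc3)cc2O[C@@H]1c1ccc(OCc2ccccc2)c(OCc2ccccc2)c1
F8 | step 20 | (2R,3R)-2-(3,4-dihydroxyphenyl)-5,7-dihydroxychroman-3-yl 3,4,5-triacetoxybenzoate | CC(=O)Oc1cc(cc(OC(C)=O)c1OC(C)=O)C(=O)O[C@@H]1Cc2c(O)cc(O)cc2O[C@@H]1c1ccc(O)c(O)c1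
F9 | step 20 | (2R,3R)-5,7-dihydroxy-2-{3,4,6-trihydroxy-5-oxo-7-[(2R,3R)-3,5,7-trihydroxychroman-2-yl]-5H-benzo[7]annulen-1-yl}chroman-3-yl 3,4,5-triacetoxybenzoate | CC(=O)Oc1cc(cc(OC(C)=O)c1OC(C)=O)C(=O)O[C@@H]1Cc2c(O)cc(O)cc2O[C@@H]1c1cc(O)c(O)c2c(=O)c(O)c([C@H]3Oc4cc(O)cc(O)c4C[C@H]3O)ccc12
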